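Ring-atom labels (C4a, C5 … C8a, O1, C2–C4) are the flavone locants of target 28 and are used for the corresponding atoms of all earlier compounds.

## Analysis of the target

Compound 28 is a flavonol. Its benzo ring A (C4a, C5, C6, C7, C8, C8a) is fused to a 4-pyranone ring C (O1, C2, C3, C4), and C2 carries ring B, a 3-hydroxy-4-methoxyphenyl group. There is no stereocenter, so the stereogenic atoms that appear on the way are transient and racemic. The sensitive groups are the two 3-methylbut-2-enyl (prenyl) chains on C6 and C8 and the electron-rich 3-hydroxy-4-pyranone with its phenols. Strong acid cyclises a prenyl chain onto a neighbouring phenol or adds HX to it, electrophilic oxidants epoxidise it, and hydrogenolysis is ruled out; the enol and phenols are easily oxidised in base and air. Ring B (from isovanillin, 21) and ring C (acyl transfer, then cyclodehydration) are routine. The difficulty is ring A: every carbon is substituted, oxygen on C5, C7 and C8a alternates with carbon on C6, C8 and C4a, and the three oxygens are all different (free hydroxyl, methyl ether, ring oxygen). Prenylation of a phloroglucinol derivative would have to place two prenyl groups on carbon without O-alkylation or over-alkylation and then methylate only the hindered oxygen between them. The route therefore assembles ring A from two small pieces that already carry the substituents: C8a, C6, C5 and C4a come from a 3-alkoxy-2-prenylcyclobutenone, and C8 and C7 from a prenylated methoxyalkyne. The only carbon this leaves bare is C4a, which is exactly where C4 has to be attached.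

## Retrosynthetic reasoning

**28 to 27 (C5–O alkyl bond).** The isopropyl ether on the C5 oxygen is cut last. This oxygen must enter as an alkyl ether because it sits on C3 of the cyclobutenone. A secondary alkyl group is chosen so that a Lewis acid removes it at low temperature, where the methyl ethers on C7 and C4' stay. Keeping C5–O capped also leaves a single phenol, on C8a, for the ring C chemistry.

**27 to 25, 24, then 20 and 23 (ring C).** Ring C is opened at O1–C2 (27, through 26, back to diketone 25), then at C2–C3 (25 back to aryl ester 24), then at the ester C–O bond (24 back to ketone 20 and acid 23). The C3 oxygen is thereby part of the side chain of 20 from the start. This avoids oxidising C3 of a finished flavone in the presence of two prenyl double bonds. It also avoids the oxidative chalcone route, which with an alkoxy group next to the ketone tends to give aurones. The forward steps must acylate a hindered, hydrogen-bonded phenol, move the aroyl group from oxygen to the α-carbon, and close the pyranone with acid while the acetal groups fall off.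

**20 to 19, 18 and 17 (C3–C4 and C4–C4a).** The C3–C4 bond is cut to aldehyde 18 and a hydroxymethyl anion equivalent, with alcohol 19 in between. The C4–C4a bond is cut to phenol 17 and a one-carbon electrophile. This is placed here because 17 has exactly one free ring position, ortho to the phenol, so the formylation has no regiochemical choice.

**17 to 12 and 4 (ring A, the key disconnection).** Ring A is cut at C8a–C8 and C6–C7, giving cyclobutenone 12 and ynol ether 4; in the forward direction the C8a–C4a bond of 12 is broken and made again, and the C8a–C6 bond of 12 is lost. Cutting here and not at the C–prenyl or C–O bonds means no aromatic substitution is needed: each ring atom arrives with its substituent. The forward reaction has to join the prenyl-bearing alkyne carbon to the carbonyl carbon of 12 and not the other way round.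

**12 to 11 and 10; 10 to 7, then 5, 6 and 2; 4 to 1 and 2.** Cyclobutenone 12 comes from dichloride 11 by removal of two chlorine atoms, and 11 from ynol ether 10 by a [2+2] cycloaddition that supplies C8a and C4a. Ynol ether 10 is cut at its propargylic C–C bond to prenyl bromide 2 and the acetylide derived from dichlorovinyl ether 7, itself from trichloroethylene 5 and propan-2-ol 6. Ynol ether 4 is cut in the same way to 2 and the acetylide from chloroacetal 1. Both ynol ethers are thus two or fewer steps from bulk chemicals.

**23 to 22 and 21 (ring B).** Acid 23 is the oxidation product of aldehyde 22, the methoxymethyl ether of isovanillin 21. The acetal is chosen because it comes off in the acid step that closes ring C.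

## Alternatives that were turned down

**Alternative 1: aryne insertion into the C–O bond of an arylpropiolic acid.**
- Disconnection: O1–C8a and C4–C4a; ring A is joined as an aryne to a C2–C3–C4 unit already bound to ring B.
- Forward key step: CsF releases the aryne from the silylaryl triflate A2 in the presence of the ring B arylpropiolic acid A3. The carboxylate oxygen adds to C8a, the aryne carbon remote from the C5 acetal oxygen; the aryl anion on C4a takes over the acyl group and gives the ortho-hydroxyaryl ynone A1. A 6-endo oxa-Michael closure would follow.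
- For: two ring A bonds form in one convergent step, the regiochemistry is set by the C5 alkoxy group, and the ynone has the oxidation level of a chromone.
- Against: A2 is a hexasubstituted benzene with the same alternating pattern plus silyl and triflate groups, so the ring A problem is moved and lengthened, not solved. The aryne is flanked at C8 by a prenyl group, and an intramolecular ene reaction with its allylic hydrogens competes with capture by a hindered carboxylate. Protonation of the aryl anion before acyl migration stops at the aryl ester. A1 has no oxygen on C3, so a late oxidation at C3 would be needed with two prenyl double bonds present.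
- Comparison: this alternative is more convergent at ring C and would be the better plan if A2 were easy to make. The chosen route instead makes the difficult ring in one step from two simple partners and carries the C3 oxygen in with the ketone side chain, at the price of a linear end game.

**Alternative 2: copper-catalysed O-arylation at C8a.**
- Disconnection: O1–C8a; ring C is closed from the enol oxygen of a 1,3-diketone onto a brominated C8a.
- Forward key step: the bromoaryl diketone A5 is heated with CuI and K2CO3; the enolate oxygen displaces bromide in an intramolecular Ullmann-type coupling and gives flavone A4.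
- For: the closure is intramolecular and generally reliable. No phenol is needed on C8a, so ring A has only two oxygens to handle, and no acyl transfer on a hindered phenol is required. On these points it is stronger than the chosen route.
- Against: A5 still needs the fully substituted ring A, now with bromine next to a prenyl group. Electrophilic bromination would not spare the prenyl double bonds, and metalation–prenylation next to an aryl bromide invites halogen–metal exchange. The C–Br bond is flanked by a prenyl and an acyl group, which slows the copper step. A4 has methyl ethers on both C5 and C7, so a chelation-controlled demethylation at C5 remains (no better than the dealkylation of the chosen route), and A4 has no C3 oxygen.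
- Comparison: the ring C closure is more robust here, but the chosen route offers the unambiguous construction of ring A with three differentiated oxygens and the C3 hydroxyl in place.

**Alternative 3: ester-blocked double Claisen rearrangement.**
- Disconnection: the two C–CH2 bonds at C6 and C8.
- Forward key step: the bis(1,1-dimethylallyl) ether A7 is heated; two aromatic [3,3] rearrangements move the allyl groups to the free ortho carbons with allylic inversion and give the linear diprenyl benzoate A6, the ester blocking C4a.
- For: it is the shortest way to the 6,8-diprenyl pattern from a cheap symmetrical phloroglucinol carboxylate. The two hydroxyls of A6 are equivalent, so no protecting group is needed on the C5 oxygen and no Lewis acid dealkylation ends the synthesis. On this point it is stronger than the chosen route.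
- Against: the two tertiary aryl ethers of A7 must be made on hydrogen-bonded, hindered phenols. At the rearrangement temperature such ethers also ionise and lose isoprene, and the first ortho-prenylphenol formed can cyclise or rearrange further. The ester of A6, flanked by two ortho hydroxyls, must then become the oxygenated ketone, and additions to 2,6-disubstituted benzoates are notoriously slow.
- Comparison: ring A may be reached in fewer steps, but the chosen route places every substituent by the connectivity of the two partners and puts the carbonyl carbon on last, at the only free position.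

Key step: step 6

## Route

Assumption: tributyl[(methoxymethoxy)methyl]stannane is taken as a purchasable reagent.

Step 1
Reactants: 1 chloroacetaldehyde dimethyl acetal (2-chloro-1,1-dimethoxyethane); 2 1-bromo-3-methylbut-2-ene (prenyl bromide)
Product: 4 1-methoxy-5-methylhex-4-en-1-yne, via sodium methoxyacetylide 3 (not isolated)
Conditions: NaNH2 (3.0 equiv), liq. NH3, −33 °C; then 2, Et2O, −33 °C; NH4Cl
Reagents that add atoms: none
Why: Two eliminations (methanol, then HCl) and a deprotonation by NaNH2 should give the alkoxyacetylide, which is alkylated at the primary allylic carbon of 2 by SN2 (one-pot alkoxyalkyne synthesis from a chloroacetal); exactly three equivalents of amide leave no strong base to isomerise the skipped enyne.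

Step 2
Reactants: 5 trichloroethylene; 6 propan-2-ol
Product: 7 (E)-1,2-dichloro-1-isopropoxyethene
Conditions: KH (1.0 equiv), THF, 0 °C; then 5, −50 °C → rt
Reagents that add atoms: none
Why: The alkoxide eliminates HCl from 5 and adds anti to the dichloroacetylene formed in situ, which should give the E dichloroenol ether (known dichlorovinyl ether synthesis from alcohols and trichloroethylene).

Step 3
Reactants: 7 (E)-1,2-dichloro-1-isopropoxyethene; 2 1-bromo-3-methylbut-2-ene
Product: 10 1-isopropoxy-5-methylhex-4-en-1-yne, via chloro(isopropoxy)ethyne 8 (not isolated), via lithium isopropoxyacetylide 9 (not isolated)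
Conditions: n-BuLi (2.2 equiv), THF, −78 → −40 °C; then 2, DMPU, −78 °C → rt
Reagents that add atoms: none
Why: The first equivalent of n-BuLi causes deprotonation and loss of LiCl, the second exchanges chlorine for lithium, and the alkoxyacetylide is alkylated by SN2 at the primary carbon of prenyl bromide; 10 is kept at or below room temperature because secondary-alkyl ynol ethers lose alkene on heating.

Step 4
Reactants: 10 1-isopropoxy-5-methylhex-4-en-1-yne
Product: 11 4,4-dichloro-3-isopropoxy-2-(3-methylbut-2-enyl)cyclobut-2-en-1-one
Conditions: Cl3CCOCl (slow addition), Zn–Cu couple, Et2O–DME, 0 °C → rt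
Reagents that add atoms: trichloroacetyl chloride, ClC(=O)C(Cl)(Cl)Cl
Why: Ketene–alkyne [2+2] cycloaddition: the nucleophilic, prenyl-bearing carbon of the ynol ether bonds to the ketene carbonyl carbon, which places isopropoxy on C3 and prenyl on C2; the ynol ether is far more nucleophilic than the trisubstituted alkene, and DME ties up ZnCl2.

Step 5
Reactants: 11 4,4-dichloro-3-isopropoxy-2-(3-methylbut-2-enyl)cyclobut-2-en-1-one
Product: 12 3-isopropoxy-2-(3-methylbut-2-enyl)cyclobut-2-en-1-one
Conditions: Zn dust, AcOH, TMEDA, EtOH, 0 °C → rt
Reagents that add atoms: none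
Why: Reductive removal of the two α-chlorine atoms by zinc under buffered conditions, the standard finish of the dichloroketene route to cyclobutenones; the vinylogous ester and the prenyl group should not be touched.

Step 6
Reactants: 12 3-isopropoxy-2-(3-methylbut-2-enyl)cyclobut-2-en-1-one; 4 1-methoxy-5-methylhex-4-en-1-yne
Product: 17 5-isopropoxy-3-methoxy-2,4-bis(3-methylbut-2-enyl)phenol, via vinylketene 13 (not isolated), via vinylcyclobutenone 14 (not isolated), via dienylketene 15 (not isolated), via cyclohexadienone 16 (not isolated)
Conditions: 4 (2 equiv), toluene, 110 °C, sealed tube; then K2CO3, MeOH, rt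
Reagents that add atoms: none
Why: Heat opens 12 by a four-electron electrocyclic reaction (the C8a–C4a bond breaks) to vinylketene 13. Ketene 13 adds to ynol ether 4 in a [2+2] cycloaddition in which the prenyl-bearing alkyne carbon bonds to the ketene carbonyl carbon (C8a–C8) and the methoxy-bearing carbon to the ketene α-carbon (C7–C6), giving vinylcyclobutenone 14. Compound 14 opens across the old C8a–C6 bond to dienylketene 15, and ring A closes by a disrotatory six-electron electrocyclisation that re-forms C8a–C4a; tautomerisation of dienone 16 gives the phenol. The closest known reaction is the thermal benzannulation of cyclobutenones with alkoxy- and siloxyalkynes, which has also been run with 3-oxygenated cyclobutenones to make resorcinol derivatives. No stereocenter remains: the quaternary carbon of 14 is racemic and is lost on ring opening, and a dienylketene of the wrong double-bond geometry cannot cyclise and returns to 14. The selectivity needed is the regiochemistry of the [2+2] step; the oxygen lone pair of 4 makes its prenyl-bearing carbon nucleophilic and the ketene carbonyl carbon is the electrophile, so the new hydroxyl (C8a) and the methoxy group (C7) should end up meta with the C8 prenyl between them. The ketene should react at the electron-rich triple bond and not at the prenyl alkenes, and 4 cannot fragment at 110 °C because its O-methyl group has no β-hydrogen. Any aryl ester formed from 17 and ketene 13 is returned to 17 by the methanolysis in the work-up.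

Step 7
Reactants: 17 5-isopropoxy-3-methoxy-2,4-bis(3-methylbut-2-enyl)phenol
Product: 18 2-hydroxy-6-isopropoxy-4-methoxy-3,5-bis(3-methylbut-2-enyl)benzaldehyde
Conditions: MgCl2, Et3N, (CH2O)n, THF, reflux; then 1 M HCl, 0 °C
Reagents that add atoms: paraformaldehyde (formaldehyde), C=O
Why: Magnesium-mediated ortho-formylation of a phenol: the magnesium phenoxide delivers formaldehyde to the ortho carbon and the benzylic alkoxide is oxidised by hydride transfer to a second formaldehyde; C4a is the only free ring position, and the basic, non-oxidising conditions spare the prenyl groups.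

Step 8
Reactants: 18 2-hydroxy-6-isopropoxy-4-methoxy-3,5-bis(3-methylbut-2-enyl)benzaldehyde
Product: 19 1-[2-hydroxy-6-isopropoxy-4-methoxy-3,5-bis(3-methylbut-2-enyl)phenyl]-2-(methoxymethoxy)ethan-1-ol (racemic)
Conditions: NaH, THF, 0 °C; then LiCH2OCH2OMe (from Bu3SnCH2OCH2OMe, n-BuLi, THF, −78 °C), −78 → −30 °C; aq. NH4Cl
Reagents that add atoms: tributyl[(methoxymethoxy)methyl]stannane, CCCC[Sn](CCCC)(CCCC)COCOC
Why: Tin–lithium exchange gives the α-alkoxy organolithium (a hydroxymethyl anion equivalent), which adds to the aldehyde of the preformed phenoxide; the new carbinol center is racemic and is removed in step 9, and the acid-sensitive product is taken on crude.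

Step 9
Reactants: 19 1-[2-hydroxy-6-isopropoxy-4-methoxy-3,5-bis(3-methylbut-2-enyl)phenyl]-2-(methoxymethoxy)ethan-1-ol
Product: 20 1-[2-hydroxy-6-isopropoxy-4-methoxy-3,5-bis(3-methylbut-2-enyl)phenyl]-2-(methoxymethoxy)ethan-1-one
Conditions: MnO2 (activated, excess), CH2Cl2, rt
Reagents that add atoms: none
Why: Selective oxidation of a benzylic alcohol by MnO2 under neutral conditions, as in the oxidation of ortho-hydroxybenzyl alcohols to ortho-hydroxyaryl carbonyl compounds; the product is stabilised by the phenol–ketone hydrogen bond, and isolated alkenes are inert to MnO2.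

Step 10
Reactants: 21 isovanillin (3-hydroxy-4-methoxybenzaldehyde)
Product: 22 4-methoxy-3-(methoxymethoxy)benzaldehyde
Conditions: MOMCl, iPr2NEt, CH2Cl2, 0 °C → rt
Reagents that add atoms: chloromethyl methyl ether, COCCl
Why: O-alkylation of the phenol with an α-chloro ether gives the methoxymethyl acetal, which survives the basic steps ahead and leaves in the acid step 14.

Step 11
Reactants: 22 4-methoxy-3-(methoxymethoxy)benzaldehyde
Product: 23 4-methoxy-3-(methoxymethoxy)benzoic acid
Conditions: NaClO2, NaH2PO4, 2-methylbut-2-ene, t-BuOH–H2O, rt
Reagents that add atoms: sodium chlorite, [Na+].[O-]Cl=O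
Why: Pinnick oxidation of the aldehyde to the acid; the buffer keeps the medium mild enough for the aryl acetal, and the alkene scavenges the hypochlorous acid formed.

Step 12
Reactants: 20 1-[2-hydroxy-6-isopropoxy-4-methoxy-3,5-bis(3-methylbut-2-enyl)phenyl]-2-(methoxymethoxy)ethan-1-one; 23 4-methoxy-3-(methoxymethoxy)benzoic acid
Product: 24 3-isopropoxy-5-methoxy-2-[2-(methoxymethoxy)acetyl]-4,6-bis(3-methylbut-2-enyl)phenyl 4-methoxy-3-(methoxymethoxy)benzoate
Conditions: EDC·HCl, DMAP, CH2Cl2, rt
Reagents that add atoms: none
Why: Steglich esterification: the acylpyridinium ion formed from the activated acid and DMAP is reactive enough for the hindered, hydrogen-bonded phenol, and no acid chloride (with HCl that would endanger the acetals) is needed.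

Step 13
Reactants: 24 3-isopropoxy-5-methoxy-2-[2-(methoxymethoxy)acetyl]-4,6-bis(3-methylbut-2-enyl)phenyl 4-methoxy-3-(methoxymethoxy)benzoate
Product: 25 1-[2-hydroxy-6-isopropoxy-4-methoxy-3,5-bis(3-methylbut-2-enyl)phenyl]-2-(methoxymethoxy)-3-[4-methoxy-3-(methoxymethoxy)phenyl]propane-1,3-dione (racemic, keto–enol mixture)
Conditions: LiN(SiMe3)2 (2.5 equiv), THF, −78 → 0 °C; aq. NH4Cl
Reagents that add atoms: none
Why: Baker–Venkataraman rearrangement: the ketone enolate attacks the neighbouring aryl ester through a six-membered transition state and the aroyl group moves from O1 to C3, forming the C2–C3 bond; α-alkoxy ketones are established substrates for this acyl transfer.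

Step 14
Reactants: 25 1-[2-hydroxy-6-isopropoxy-4-methoxy-3,5-bis(3-methylbut-2-enyl)phenyl]-2-(methoxymethoxy)-3-[4-methoxy-3-(methoxymethoxy)phenyl]propane-1,3-dione
Product: 27 3-hydroxy-2-(3-hydroxy-4-methoxyphenyl)-5-isopropoxy-7-methoxy-6,8-bis(3-methylbut-2-enyl)chromen-4-one, via bis-MOM flavone 26 (not isolated)
Conditions: 3 M aq. HCl, MeOH–THF, 50 °C
Reagents that add atoms: none
Why: Acid-catalysed cyclodehydration (the phenol adds to the aroyl ketone, then water is lost) closes ring C, and the same medium cleaves both methoxymethyl acetals; at this stage no prenyl group has a free hydroxyl next to it, so acid-induced chroman formation is not possible.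

Step 15
Reactants: 27 3-hydroxy-2-(3-hydroxy-4-methoxyphenyl)-5-isopropoxy-7-methoxy-6,8-bis(3-methylbut-2-enyl)chromen-4-one
Product: 28 3,5-dihydroxy-2-(3-hydroxy-4-methoxyphenyl)-7-methoxy-6,8-bis(3-methylbut-2-enyl)chromen-4-one
Conditions: BCl3 (4 equiv), CH2Cl2, −78 → −40 °C; then MeOH, aq. NaHCO3
Reagents that add atoms: none
Why: Lewis acid cleavage of an aryl isopropyl ether by BCl3, helped by chelation of boron between the C5 oxygen and the C4 carbonyl; the secondary alkyl group should leave at a temperature where the methyl ethers on C7 and C4' persist, and the freed C5 hydroxyl stays bound to the carbonyl and away from the C6 prenyl group.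

## Compound list

1 | chloroacetaldehyde dimethyl acetal (2-chloro-1,1-dimethoxyethane) | COC(CCl)OC | starting material
2 | 1-bromo-3-methylbut-2-ene (prenyl bromide) | CC(C)=CCBr | starting material
3 | sodium methoxyacetylide (formed in the flask) | [Na+].[C-]#COC | intermediate
4 | 1-methoxy-5-methylhex-4-en-1-yne | COC#CCC=C(C)C | intermediate
5 | trichloroethylene | ClC=C(Cl)Cl | starting material
6 | propan-2-ol | CC(C)O | starting material
7 | (E)-1,2-dichloro-1-isopropoxyethene | Cl/C=C(/Cl)OC(C)C | intermediate
8 | 1-chloro-2-isopropoxyethyne (formed in the flask) | CC(C)OC#CCl | intermediate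
9 | lithium isopropoxyacetylide (formed in the flask) | [Li+].[C-]#COC(C)C | intermediate
10 | 1-isopropoxy-5-methylhex-4-en-1-yne | CC(C)OC#CCC=C(C)C | intermediate
11 | 4,4-dichloro-3-isopropoxy-2-(3-methylbut-2-enyl)cyclobut-2-en-1-one | CC(C)=CCC1=C(OC(C)C)C(Cl)(Cl)C1=O | intermediate
12 | 3-isopropoxy-2-(3-methylbut-2-enyl)cyclobut-2-en-1-one | CC(C)=CCC1=C(OC(C)C)CC1=O | intermediate
13 | 3-isopropoxy-2-(3-methylbut-2-enyl)buta-1,3-dien-1-one (vinylketene, formed in the flask) | C=C(OC(C)C)C(CC=C(C)C)=C=O | intermediate
14 | 4-(1-isopropoxyethenyl)-3-methoxy-2,4-bis(3-methylbut-2-enyl)cyclobut-2-en-1-one (racemic, formed in the flask) | C=C(OC(C)C)C1(CC=C(C)C)C(OC)=C(CC=C(C)C)C1=O | intermediate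
15 | (3E)-5-isopropoxy-3-methoxy-2,4-bis(3-methylbut-2-enyl)hexa-1,3,5-trien-1-one (dienylketene, formed in the flask) | C(=C=O)(CC=C(C)C)/C(OC)=C(\C(OC(C)C)=C)CC=C(C)C | intermediate
16 | 5-isopropoxy-3-methoxy-2,4-bis(3-methylbut-2-enyl)cyclohexa-2,4-dien-1-one (formed in the flask) | CC(C)=CCC1=C(OC)C(CC=C(C)C)=C(OC(C)C)CC1=O | intermediate
17 | 5-isopropoxy-3-methoxy-2,4-bis(3-methylbut-2-enyl)phenol | COc1c(CC=C(C)C)c(O)cc(OC(C)C)c1CC=C(C)C | intermediate
18 | 2-hydroxy-6-isopropoxy-4-methoxy-3,5-bis(3-methylbut-2-enyl)benzaldehyde | COc1c(CC=C(C)C)c(O)c(C=O)c(OC(C)C)c1CC=C(C)C | intermediate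
19 | 1-[2-hydroxy-6-isopropoxy-4-methoxy-3,5-bis(3-methylbut-2-enyl)phenyl]-2-(methoxymethoxy)ethan-1-ol (racemic) | COCOCC(O)c1c(O)c(CC=C(C)C)c(OC)c(CC=C(C)C)c1OC(C)C | intermediate
20 | 1-[2-hydroxy-6-isopropoxy-4-methoxy-3,5-bis(3-methylbut-2-enyl)phenyl]-2-(methoxymethoxy)ethan-1-one | COCOCC(=O)c1c(O)c(CC=C(C)C)c(OC)c(CC=C(C)C)c1OC(C)C | intermediate
21 | isovanillin (3-hydroxy-4-methoxybenzaldehyde) | COc1ccc(C=O)cc1O | starting material
22 | 4-methoxy-3-(methoxymethoxy)benzaldehyde | COCOc1cc(C=O)ccc1OC | intermediate
23 | 4-methoxy-3-(methoxymethoxy)benzoic acid | COCOc1cc(C(=O)O)ccc1OC | intermediate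
24 | 3-isopropoxy-5-methoxy-2-[2-(methoxymethoxy)acetyl]-4,6-bis(3-methylbut-2-enyl)phenyl 4-methoxy-3-(methoxymethoxy)benzoate | COCOCC(=O)c1c(OC(=O)c2ccc(OC)c(OCOC)c2)c(CC=C(C)C)c(OC)c(CC=C(C)C)c1OC(C)C | intermediate
25 | 1-[2-hydroxy-6-isopropoxy-4-methoxy-3,5-bis(3-methylbut-2-enyl)phenyl]-2-(methoxymethoxy)-3-[4-methoxy-3-(methoxymethoxy)phenyl]propane-1,3-dione (racemic) | COCOC(C(=O)c1ccc(OC)c(OCOC)c1)C(=O)c1c(O)c(CC=C(C)C)c(OC)c(CC=C(C)C)c1OC(C)C | intermediate
26 | 5-isopropoxy-7-methoxy-3-(methoxymethoxy)-2-[4-methoxy-3-(methoxymethoxy)phenyl]-6,8-bis(3-methylbut-2-enyl)chromen-4-one (formed in the flask) | COCOc1cc(-c2oc3c(CC=C(C)C)c(OC)c(CC=C(C)C)c(OC(C)C)c3c(=O)c2OCOC)ccc1OC | intermediate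
27 | 3-hydroxy-2-(3-hydroxy-4-methoxyphenyl)-5-isopropoxy-7-methoxy-6,8-bis(3-methylbut-2-enyl)chromen-4-one | COc1ccc(-c2oc3c(CC=C(C)C)c(OC)c(CC=C(C)C)c(OC(C)C)c3c(=O)c2O)cc1O | intermediate
28 | 3,5-dihydroxy-2-(3-hydroxy-4-methoxyphenyl)-7-methoxy-6,8-bis(3-methylbut-2-enyl)chromen-4-one (CNP0261856.0) | COc1ccc(-c2oc3c(CC=C(C)C)c(OC)c(CC=C(C)C)c(O)c3c(=O)c2O)cc1O | target

## Step count and least certain steps

Total: 15 steps. Longest linear sequence: 12 steps (steps 2, 3, 4, 5, 6, 7, 8, 9, 12, 13, 14, 15, from trichloroethylene 5). Steps 1 and 10–11 are side branches.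

**Step 6 (key step).** The alkoxy group stabilises cyclobutenone 12, so ring opening may need a temperature at which vinylketene 13 is lost by dimerisation and by O-acylation of the product phenol faster than ynol ether 4 captures it. The fallback sets out from 12 and comes back at 14, and makes ketene 13 by elimination instead of electrocyclic opening. Sodium isopropoxide in propan-2-ol adds to the carbonyl of 12 and the ring opens to isopropyl (E)-3-isopropoxy-2-(3-methylbut-2-enyl)but-2-enoate F1. Saponification with LiOH gives (E)-3-isopropoxy-2-(3-methylbut-2-enyl)but-2-enoic acid F2, and a neutral chlorinating agent (1-chloro-N,N,2-trimethylpropenylamine) gives (E)-3-isopropoxy-2-(3-methylbut-2-enyl)but-2-enoyl chloride F3. Slow addition of Et3N to F3 and 4 in CH2Cl2 at 0 °C should generate 13 by 1,4-dehydrochlorination and give 14 at low temperature; gentle warming then carries 14 on to 17.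

**Step 4.** Dichloroketene may also add to the prenyl double bond, and ZnCl2 or warming may degrade the acid- and heat-sensitive ynol ether 10 before the cycloaddition is complete. The fallback sets out from 10 and comes back at 12. Ketene gas (from pyrolysis of acetone) is passed into 10 in CH2Cl2 at 0 °C, the known cycloaddition of alkoxyalkynes with the parent ketene; it gives 12 directly, without zinc salts and without the dichloride 11 (no new compound arises, F0).

**Step 9 (with step 8).** The benzylic alcohol 19 has three oxygen donors on its ring and may ionise to an ortho-quinone methide during handling, and MnO2 may attack the free phenol instead of the hindered carbinol. The fallback sets out from 17 and comes back at 20, and replaces the aldehyde, the alcohol and the oxidation by a directed metalation. Dihydropyran with pyridinium tosylate gives 2-[5-isopropoxy-3-methoxy-2,4-bis(3-methylbut-2-enyl)phenoxy]oxane F4. Treatment with n-BuLi in THF at 0 °C lithiates C4a, the only ring hydrogen, between the two ether oxygens, and N-methoxy-2-(methoxymethoxy)-N-methylacetamide acylates the aryllithium to 1-[2-isopropoxy-4-methoxy-3,5-bis(3-methylbut-2-enyl)-6-(oxan-2-yloxy)phenyl]-2-(methoxymethoxy)ethan-1-one F5. Pyridinium tosylate in methanol then removes only the aryl tetrahydropyranyl acetal and gives 20.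

**Step 13 (with step 12).** The phenol of 20 is flanked on both sides and hydrogen-bonded, so O-acylation may stay incomplete, and the amide base may cleave the aryl ester of 24 instead of triggering acyl transfer. The fallback sets out from 20 and 23 and comes back at 25, and forms the C2–C3 bond by an intermolecular Claisen condensation without the ester 24. Acid 23 and carbonyldiimidazole give 1-[4-methoxy-3-(methoxymethoxy)benzoyl]imidazole F6. The dianion of 20 (LiN(SiMe3)2, 3 equiv, THF, −78 °C) is C-acylated by F6 to give 25.

**Step 15.** BCl3 and the HCl it releases may add to the prenyl double bonds or close the C6 prenyl group onto the freed C5 hydroxyl as a chroman, on the most valuable intermediate of the route. The fallback sets out from 18 and comes back at 28, and exchanges the isopropyl group for an acetal early, so that the last step is acid alone.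
- Aldehyde 18 is dealkylated next to the formyl group with MgI2·OEt2 in THF, a chelation-driven cleavage of the type known to spare prenyl groups in 5-O-alkyl prenylflavanones. This gives 2,6-dihydroxy-4-methoxy-3,5-bis(3-methylbut-2-enyl)benzaldehyde F7.
- One equivalent of MOMCl with K2CO3 in acetone protects one of the two equivalent hydroxyls and gives 2-hydroxy-4-methoxy-6-(methoxymethoxy)-3,5-bis(3-methylbut-2-enyl)benzaldehyde F8.
- The chemistry of steps 8, 9, 12 and 13 then gives, in turn:
  - 1-[2-hydroxy-4-methoxy-6-(methoxymethoxy)-3,5-bis(3-methylbut-2-enyl)phenyl]-2-(methoxymethoxy)ethan-1-ol F9;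
  - 1-[2-hydroxy-4-methoxy-6-(methoxymethoxy)-3,5-bis(3-methylbut-2-enyl)phenyl]-2-(methoxymethoxy)ethan-1-one F10;
  - 5-methoxy-3-(methoxymethoxy)-2-[2-(methoxymethoxy)acetyl]-4,6-bis(3-methylbut-2-enyl)phenyl 4-methoxy-3-(methoxymethoxy)benzoate F11;
  - 1-[2-hydroxy-4-methoxy-6-(methoxymethoxy)-3,5-bis(3-methylbut-2-enyl)phenyl]-2-(methoxymethoxy)-3-[4-methoxy-3-(methoxymethoxy)phenyl]propane-1,3-dione F12.
- The acid conditions of step 14 then close ring C and remove all three acetals to give 28.

## Further compounds

F1 | step 6 | isopropyl (E)-3-isopropoxy-2-(3-methylbut-2-enyl)but-2-enoate | C/C(OC(C)C)=C(/CC=C(C)C)C(=O)OC(C)C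
F2 | step 6 | (E)-3-isopropoxy-2-(3-methylbut-2-enyl)but-2-enoic acid | C/C(OC(C)C)=C(/CC=C(C)C)C(=O)O
F3 | step 6 | (E)-3-isopropoxy-2-(3-methylbut-2-enyl)but-2-enoyl chloride | C/C(OC(C)C)=C(/CC=C(C)C)C(Cl)=O
F0 | step 4 | none | none
F4 | step 9 | 2-[5-isopropoxy-3-methoxy-2,4-bis(3-methylbut-2-enyl)phenoxy]oxane (racemic) | COc1c(CC=C(C)C)c(OC2CCCCO2)cc(OC(C)C)c1CC=C(C)C
F5 | step 9 | 1-[2-isopropoxy-4-methoxy-3,5-bis(3-methylbut-2-enyl)-6-(oxan-2-yloxy)phenyl]-2-(methoxymethoxy)ethan-1-one (racemic) | COCOCC(=O)c1c(OC2CCCCO2)c(CC=C(C)C)c(OC)c(CC=C(C)C)c1OC(C)C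
F6 | step 13 | 1-[4-methoxy-3-(methoxymethoxy)benzoyl]imidazole | COCOc1cc(C(=O)n2ccnc2)ccc1OC
F7 | step 15 | 2,6-dihydroxy-4-methoxy-3,5-bis(3-methylbut-2-enyl)benzaldehyde | O=Cc1c(O)c(CC=C(C)C)c(OC)c(CC=C(C)C)c1O
F8 | step 15 | 2-hydroxy-4-methoxy-6-(methoxymethoxy)-3,5-bis(3-methylbut-2-enyl)benzaldehyde | COCOc1c(C=O)c(O)c(CC=C(C)C)c(OC)c1CC=C(C)C
F9 | step 15 | 1-[2-hydroxy-4-methoxy-6-(methoxymethoxy)-3,5-bis(3-methylbut-2-enyl)phenyl]-2-(methoxymethoxy)ethan-1-ol (racemic) | COCOCC(O)c1c(O)c(CC=C(C)C)c(OC)c(CC=C(C)C)c1OCOC
F10 | step 15 | 1-[2-hydroxy-4-methoxy-6-(methoxymethoxy)-3,5-bis(3-methylbut-2-enyl)phenyl]-2-(methoxymethoxy)ethan-1-one | COCOCC(=O)c1c(O)c(CC=C(C)C)c(OC)c(CC=C(C)C)c1OCOC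
F11 | step 15 | 5-methoxy-3-(methoxymethoxy)-2-[2-(methoxymethoxy)acetyl]-4,6-bis(3-methylbut-2-enyl)phenyl 4-methoxy-3-(methoxymethoxy)benzoate | COCOCC(=O)c1c(OC(=O)c2ccc(OC)c(OCOC)c2)c(CC=C(C)C)c(OC)c(CC=C(C)C)c1OCOC
F12 | step 15 | 1-[2-hydroxy-4-methoxy-6-(methoxymethoxy)-3,5-bis(3-methylbut-2-enyl)phenyl]-2-(methoxymethoxy)-3-[4-methoxy-3-(methoxymethoxy)phenyl]propane-1,3-dione (racemic) | COCOC(C(=O)c1ccc(OC)c(OCOC)c1)C(=O)c1c(O)c(CC=C(C)C)c(OC)c(CC=C(C)C)c1OCOC
A1 | alternative 1 | 1-[2-hydroxy-4-methoxy-6-(methoxymethoxy)-3,5-bis(3-methylbut-2-enyl)phenyl]-3-[4-methoxy-3-(methoxymethoxy)phenyl]prop-2-yn-1-one | COCOc1cc(C#CC(=O)c2c(O)c(CC=C(C)C)c(OC)c(CC=C(C)C)c2OCOC)ccc1OC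
A2 | alternative 1 | [3-methoxy-5-(methoxymethoxy)-2,4-bis(3-methylbut-2-enyl)-6-(trimethylsilyl)phenyl] trifluoromethanesulfonate | COCOc1c([Si](C)(C)C)c(OS(=O)(=O)C(F)(F)F)c(CC=C(C)C)c(OC)c1CC=C(C)C
A3 | alternative 1 | 3-[4-methoxy-3-(methoxymethoxy)phenyl]prop-2-ynoic acid | COCOc1cc(C#CC(=O)O)ccc1OC
A4 | alternative 2 | 5,7-dimethoxy-2-[4-methoxy-3-(methoxymethoxy)phenyl]-6,8-bis(3-methylbut-2-enyl)chromen-4-one | COCOc1cc(-c2cc(=O)c3c(OC)c(CC=C(C)C)c(OC)c(CC=C(C)C)c3o2)ccc1OC
A5 | alternative 2 | 1-[2-bromo-4,6-dimethoxy-3,5-bis(3-methylbut-2-enyl)phenyl]-3-[4-methoxy-3-(methoxymethoxy)phenyl]propane-1,3-dione | COCOc1cc(C(=O)CC(=O)c2c(Br)c(CC=C(C)C)c(OC)c(CC=C(C)C)c2OC)ccc1OC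
A6 | alternative 3 | methyl 2,6-dihydroxy-4-methoxy-3,5-bis(3-methylbut-2-enyl)benzoate | COC(=O)c1c(O)c(CC=C(C)C)c(OC)c(CC=C(C)C)c1O
A7 | alternative 3 | methyl 4-methoxy-2,6-bis(2-methylbut-3-en-2-yloxy)benzoate | COC(=O)c1c(OC(C)(C)C=C)cc(OC)cc1OC(C)(C)C=C
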